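**Plan**

1. Cuts: the acyl–O bond of the C5 ester; the lactone O–C6 bond, read as an ether bridge O8 that joins C6 and C9; C11=C13 (Mannich methylenation); C1–C2 (acetylide onto a C1 ketone); C5–O (enolate hydroxylation); C5–C6 and C9–C10 ((4+3) cycloaddition of a 3-substituted furan and a methyl-substituted oxyallyl cation).
2. Enabling feature: the lactone oxygen on C6 (α) and the free hydroxyl on C9 (β) are trans and 1,4-related across C7–C8 of the cycloheptane, and the γ-lactone is cis-fused at C6–C7. This is the pattern left when the bridging oxygen of an 8-oxabicyclo[3.2.1]octane is displaced at C6, with inversion, by a carboxyl held on the endo face at C7.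
3. Forward order: furan to oxabicyclic ketone (carbocycle and tetrahydrofuran bridge formed together), exo hydrogenation, C5 hydroxylation, C1 alkynylation, α-methylenation, C5 esterification, alkyne hydration, then the bridge-to-lactone switch that closes the lactone and opens the bicycle, and desilylation.
4. Stereochemistry: C10 from the cycloaddition (equatorial methyl); C7 from exo-face hydrogenation; C5 and C1 from exo-face attack on the rigid bicycle; C9 from the retained bridge oxygen; C6 by inversion in the key step. C4 and the ester stereocentre come from (R)-but-3-yn-2-ol and (R)-2-methylbutanoic acid. The absolute configuration of the ring is fixed when the racemic bicyclic ketone is joined to the enantiopure alkyne and the two diastereomers are separated.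

Key step: step 10

Remark (labels): C1 is the carbinol carbon carrying the chain C2(=O)–C3H2–C4H(OH)–C15H3; C5 = CH–O–ester; C6 = CH–O(lactone); C7 = ring-fusion CH; C8 = CH2; C9 = CHOH; C10 = CH(C14H3); C11, C12, C13 = α-carbon, carbonyl and exocyclic CH2 of the lactone. β is the face of the C5 and C9 oxygens and of the ether bridge O8; α is the other face.
Remark (assignment): CIP analysis of the given SMILES makes the side-chain carbinol (R) and the ester an (R)-2-methylbutanoate.
Remark (assumptions): the four starting materials are taken as commercial. The intermediates from the cycloadduct up to the α-hydroxy ketone are racemic, and their SMILES show the enantiomer that is carried on.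

**Route**

Step 1
Reactants: 1 2-(furan-3-yl)acetic acid
Product: 2 tert-butyl 2-(furan-3-yl)acetate
Conditions: Me2NCH(OtBu)2, toluene, 80 °C
Reagents that add atoms: N,N-dimethylformamide di-tert-butyl acetal, CN(C)C(OC(C)(C)C)OC(C)(C)C
Why: Alkylation of the carboxylate by the amide acetal under neutral conditions should spare the furan and give the tert-butyl ester, which resists the bases and nucleophiles of steps 4 to 7 and is shed as 2-methylpropene in step 10.

Step 2
Reactants: 2 tert-butyl 2-(furan-3-yl)acetate; 3 3-chlorobutan-2-one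
Product: 4 racemic tert-butyl 2-(2-methyl-3-oxo-8-oxabicyclo[3.2.1]oct-6-en-6-yl)acetate (C10 methyl equatorial)
Conditions: 3 (3 equiv), Et3N, CF3CH2OH, 0 °C → rt
Reagents that add atoms: none
Why: (4+3) cycloaddition: 3 should ionise in the non-nucleophilic alcohol to the 1-methyl-2-oxyallyl cation, which adds across the two α-carbons of the furan, dearomatising it and forming the seven-membered carbocycle and the ether bridge O8 at once; the compact transition state and amine equilibration should place the C10 methyl equatorial (α, anti to O8), and the more nucleophilic furan carbon next to the side chain should bond first to the unsubstituted cation terminus, which puts the methyl-bearing carbon at the remote bridgehead.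

Step 3
Reactants: 4 racemic tert-butyl 2-(2-methyl-3-oxo-8-oxabicyclo[3.2.1]oct-6-en-6-yl)acetate
Product: 5 racemic tert-butyl 2-(2-methyl-3-oxo-8-oxabicyclo[3.2.1]octan-6-yl)acetate (side chain 6-endo)
Conditions: H2 (1 atm), Pd/C, EtOAc, rt
Reagents that add atoms: none
Why: Heterogeneous hydrogenation should deliver both hydrogens to the exo (β) face of the trisubstituted alkene, the face of the oxygen bridge, so that C7 is set with its acetate arm endo (α).

Step 4
Reactants: 5 racemic tert-butyl 2-(2-methyl-3-oxo-8-oxabicyclo[3.2.1]octan-6-yl)acetate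
Product: 7 racemic tert-butyl 2-(4-hydroxy-2-methyl-3-oxo-8-oxabicyclo[3.2.1]octan-6-yl)acetate (C5 hydroxyl axial), via sodium enolate 6 (not isolated)
Conditions: NaN(SiMe3)2, THF, −78 °C; then 2-(phenylsulfonyl)-3-phenyloxaziridine, −78 °C; aq. NH4Cl
Reagents that add atoms: 2-(phenylsulfonyl)-3-phenyloxaziridine, O=S(=O)(c1ccccc1)N1OC1c1ccccc1
Why: Enolate hydroxylation with an N-sulfonyloxaziridine: the hindered amide base should remove the axial proton of the unsubstituted α-methylene (C5) rather than the proton at methyl-bearing C10 or the less acidic ester protons, and oxygen transfer to the open exo face should set the C5 hydroxyl axial and β; at −78 °C the enolate should not expel the bridging oxygen.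

Step 5
Reactants: 8 (R)-but-3-yn-2-ol
Product: 9 (R)-tert-butyl(but-3-yn-2-yloxy)dimethylsilane
Conditions: TBSCl, imidazole, DMF, rt
Reagents that add atoms: tert-butyldimethylsilyl chloride, CC(C)(C)[Si](C)(C)Cl
Why: Standard silylation of the secondary alcohol, which leaves the (R) stereocentre (the future C4) untouched.

Step 6
Reactants: 7 racemic tert-butyl 2-(4-hydroxy-2-methyl-3-oxo-8-oxabicyclo[3.2.1]octan-6-yl)acetate; 9 (R)-tert-butyl(but-3-yn-2-yloxy)dimethylsilane
Product: 11 tert-butyl 2-{3-[(3R)-3-(tert-butyldimethylsilyloxy)but-1-yn-1-yl]-3,4-dihydroxy-2-methyl-8-oxabicyclo[3.2.1]octan-6-yl}acetate (single enantiomer; C1 alkynyl β; C1 hydroxyl α; C5 hydroxyl β), via lithium acetylide 10 (not isolated)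
Conditions: 9 (2.5 equiv), n-BuLi, THF, −78 °C; then 7, −78 → −30 °C; aq. NH4Cl; chromatographic separation of the two diastereomers
Reagents that add atoms: none
Why: 1,2-Addition of a lithium acetylide to the ketone: the first equivalent deprotonates the C5 hydroxyl and returns as 9, the second should attack C1 from the exo (β) face because the endo face is closed by the C7–C8 bridge and its side chain, giving the equatorial β-alkynyl group and the axial α-hydroxyl; each enantiomer of 7 should react in this way, and of the two diastereomers formed with the (R)-alkyne the one drawn is carried on.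

Step 7
Reactants: 11 tert-butyl 2-{3-[(3R)-3-(tert-butyldimethylsilyloxy)but-1-yn-1-yl]-3,4-dihydroxy-2-methyl-8-oxabicyclo[3.2.1]octan-6-yl}acetate
Product: 15 tert-butyl 2-{3-[(3R)-3-(tert-butyldimethylsilyloxy)but-1-yn-1-yl]-3,4-dihydroxy-2-methyl-8-oxabicyclo[3.2.1]octan-6-yl}prop-2-enoate, via trilithium salt 12 (not isolated), via Mannich base 13 (not isolated), via ammonium iodide 14 (not isolated)
Conditions: LiN(iPr)2 (3.3 equiv), THF, −78 → −40 °C; CH2=NMe2+ I−, −78 °C → rt; aq. NH4Cl; MeI, MeOH, rt; aq. NaHCO3, CH2Cl2, rt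
Reagents that add atoms: dimethyl(methylidene)ammonium iodide, C=[N+](C)C.[I-]
Why: Mannich methylenation: with the ketone gone the ester α-methylene is the only acidic C–H, its lithium enolate should be aminomethylated by the iminium salt, and quaternisation followed by E1cB loss of trimethylamine should give the acrylate (the future C11=C13).

Step 8
Reactants: 15 tert-butyl 2-{3-[(3R)-3-(tert-butyldimethylsilyloxy)but-1-yn-1-yl]-3,4-dihydroxy-2-methyl-8-oxabicyclo[3.2.1]octan-6-yl}prop-2-enoate; 16 (R)-2-methylbutanoic acid
Product: 17 tert-butyl 2-{3-[(3R)-3-(tert-butyldimethylsilyloxy)but-1-yn-1-yl]-3-hydroxy-2-methyl-4-[(2R)-2-methylbutanoyloxy]-8-oxabicyclo[3.2.1]octan-6-yl}prop-2-enoate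
Conditions: DCC, DMAP (cat.), CH2Cl2, 0 °C → rt
Reagents that add atoms: none
Why: Steglich esterification should acylate the secondary C5 hydroxyl and leave the tertiary C1 hydroxyl, which is trans-diaxial to it and so cannot take over the acyl group; the α-stereocentre of the acid carries no activating group and should survive.

Step 9
Reactants: 17 tert-butyl 2-{3-[(3R)-3-(tert-butyldimethylsilyloxy)but-1-yn-1-yl]-3-hydroxy-2-methyl-4-[(2R)-2-methylbutanoyloxy]-8-oxabicyclo[3.2.1]octan-6-yl}prop-2-enoate
Product: 18 tert-butyl 2-{3-[(3R)-3-(tert-butyldimethylsilyloxy)butanoyl]-3-hydroxy-2-methyl-4-[(2R)-2-methylbutanoyloxy]-8-oxabicyclo[3.2.1]octan-6-yl}prop-2-enoate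
Conditions: Ph3PAuNTf2 (5 mol%), H2O (5 equiv), 1,4-dioxane, 40 °C
Reagents that add atoms: water, O
Why: Alkyne hydration under cationic gold catalysis with neighbouring-group participation: the carbonyl oxygen of the C5 ester, gauche to the alkynyl group, should attack the activated alkyne at C2 (6-exo-dig), and hydrolysis of the dioxinium intermediate should return the ester and place the ketone at C2 and not at C3; C4 is not touched.

Step 10
Reactants: 18 tert-butyl 2-{3-[(3R)-3-(tert-butyldimethylsilyloxy)butanoyl]-3-hydroxy-2-methyl-4-[(2R)-2-methylbutanoyloxy]-8-oxabicyclo[3.2.1]octan-6-yl}prop-2-enoate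
Product: 21 C4 tert-butyldimethylsilyl ether of the target (cis-fused α-methylene-γ-lactone; free C9 and C1 hydroxyls), via silyl ester 19 (not isolated), via silylated lactone 20 (not isolated)
Conditions: Me3SiOTf (4 equiv), 2,6-di-tert-butyl-4-methylpyridine (2.2 equiv), CH2Cl2, 0 °C → rt; then AcOH–THF–H2O, rt
Reagents that add atoms: none
Why: Proposed new method: Me3SiOTf should first turn the tert-butyl ester into the silyl ester 19 (loss of 2-methylpropene, C1 hydroxyl capped) and then silylate the bridging oxygen O8; in this oxonium ion the carbonyl oxygen of the C12 carboxyl, held on the endo (α) face at C7 and therefore anti-periplanar to the C6–O8 bond, displaces O8 at C6 in SN2 fashion while its silyl group passes on, so that the silyl cation is regenerated. The closest known reaction types are the Lewis acid-promoted cleavage of tetrahydrofurans and oxabicyclic ethers by silyl or acyl electrophiles with capture of a nucleophile under inversion and, for the ring closure, the anti 5-exo opening of epoxides and iodonium ions by a γ-carboxyl group; the lactonising, intramolecular cleavage of an 8-oxabicyclo[3.2.1]octane is the new element. The γ-lactone (O–C6–C7–C11–C12) closes 5-exo-tet, and the same event opens the tetrahydrofuran ring of the bicycle and leaves the monocyclic cycloheptane. C6 is set by inversion (lactone oxygen α, cis to the C7–C11 bond and trans to the C5 ester), C9 keeps its oxygen with retention and becomes the free β-hydroxyl, and C7 was fixed in step 3. The step needs cleavage of C6–O8 and not of C9–O8, and attack by the carboxyl and not by another oxygen: only the C7 carboxyl reaches the back lobe of a bridge C–O bond through a five-membered transition state (C9 would need a bridged six-membered one), the C5 ester and the C2 ketone lie on the β face syn to the bridge, the C1 hydroxyl is silylated, and neither triflate nor the hindered pyridine is a competing nucleophile.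

Step 11
Reactants: 21 C4 tert-butyldimethylsilyl ether of the target
Product: 22 target CNP0291806.5
Conditions: HF·pyridine, THF, 0 °C → rt
Reagents that add atoms: none
Why: Fluoride-mediated cleavage of the secondary silyl ether under mildly acidic conditions should spare the α-methylene lactone, the ester and the β-hydroxy ketone and give the target.

**Compound list**

1 | 2-(furan-3-yl)acetic acid | OC(=O)Cc1ccoc1 | starting material
2 | tert-butyl 2-(furan-3-yl)acetate | CC(C)(C)OC(=O)Cc1ccoc1 | intermediate
3 | 3-chlorobutan-2-one (racemic) | CC(Cl)C(C)=O | starting material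
4 | racemic tert-butyl 2-(2-methyl-3-oxo-8-oxabicyclo[3.2.1]oct-6-en-6-yl)acetate; C10 methyl equatorial (α) | [C@@H]12C(CC(=O)OC(C)(C)C)=C[C@@H](O1)[C@H](C)C(=O)C2 | intermediate
5 | racemic tert-butyl 2-(2-methyl-3-oxo-8-oxabicyclo[3.2.1]octan-6-yl)acetate; side chain endo (C7 α) | [C@@H]12[C@H](CC(=O)OC(C)(C)C)C[C@@H](O1)[C@H](C)C(=O)C2 | intermediate
6 | sodium enolate of 5 (C1–ONa, C1=C5) | [C@@H]12[C@H](CC(=O)OC(C)(C)C)C[C@@H](O1)[C@H](C)C(O[Na])=C2 | intermediate
7 | racemic tert-butyl 2-(4-hydroxy-2-methyl-3-oxo-8-oxabicyclo[3.2.1]octan-6-yl)acetate; C5 hydroxyl axial (β) | [C@@H]12[C@H](CC(=O)OC(C)(C)C)C[C@@H](O1)[C@H](C)C(=O)[C@H]2O | intermediate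
8 | (R)-but-3-yn-2-ol | C#C[C@@H](C)O | starting material
9 | (R)-tert-butyl(but-3-yn-2-yloxy)dimethylsilane | C#C[C@@H](C)O[Si](C)(C)C(C)(C)C | intermediate
10 | lithium acetylide of 9 | [Li]C#C[C@@H](C)O[Si](C)(C)C(C)(C)C | intermediate
11 | tert-butyl 2-{3-[(3R)-3-(tert-butyldimethylsilyloxy)but-1-yn-1-yl]-3,4-dihydroxy-2-methyl-8-oxabicyclo[3.2.1]octan-6-yl}acetate; C1 alkynyl β, C1–OH α, C5–OH β | [C@@H]12[C@H](CC(=O)OC(C)(C)C)C[C@@H](O1)[C@H](C)[C@@](O)(C#C[C@@H](C)O[Si](C)(C)C(C)(C)C)[C@H]2O | intermediate
12 | trilithium salt of 11 (two alkoxides and the ester enolate) | [C@@H]12[C@H](C=C(O[Li])OC(C)(C)C)C[C@@H](O1)[C@H](C)[C@@](O[Li])(C#C[C@@H](C)O[Si](C)(C)C(C)(C)C)[C@H]2O[Li] | intermediate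
13 | Mannich base: 3-(dimethylamino)propanoate analogue of 11 (both C11 epimers) | [C@@H]12[C@H](C(CN(C)C)C(=O)OC(C)(C)C)C[C@@H](O1)[C@H](C)[C@@](O)(C#C[C@@H](C)O[Si](C)(C)C(C)(C)C)[C@H]2O | intermediate
14 | trimethylammonium iodide of 13 | [C@@H]12[C@H](C(C[N+](C)(C)C)C(=O)OC(C)(C)C)C[C@@H](O1)[C@H](C)[C@@](O)(C#C[C@@H](C)O[Si](C)(C)C(C)(C)C)[C@H]2O.[I-] | intermediate
15 | tert-butyl 2-{3-[(3R)-3-(tert-butyldimethylsilyloxy)but-1-yn-1-yl]-3,4-dihydroxy-2-methyl-8-oxabicyclo[3.2.1]octan-6-yl}prop-2-enoate | [C@@H]12[C@H](C(=C)C(=O)OC(C)(C)C)C[C@@H](O1)[C@H](C)[C@@](O)(C#C[C@@H](C)O[Si](C)(C)C(C)(C)C)[C@H]2O | intermediate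
16 | (R)-2-methylbutanoic acid | CC[C@@H](C)C(=O)O | starting material
17 | C5 (2R)-2-methylbutanoate of 15 | [C@@H]12[C@H](C(=C)C(=O)OC(C)(C)C)C[C@@H](O1)[C@H](C)[C@@](O)(C#C[C@@H](C)O[Si](C)(C)C(C)(C)C)[C@H]2OC(=O)[C@H](C)CC | intermediate
18 | C2 ketone: tert-butyl 2-{3-[(3R)-3-(tert-butyldimethylsilyloxy)butanoyl]-3-hydroxy-2-methyl-4-[(2R)-2-methylbutanoyloxy]-8-oxabicyclo[3.2.1]octan-6-yl}prop-2-enoate | [C@@H]12[C@H](C(=C)C(=O)OC(C)(C)C)C[C@@H](O1)[C@H](C)[C@@](O)(C(=O)C[C@@H](C)O[Si](C)(C)C(C)(C)C)[C@H]2OC(=O)[C@H](C)CC | intermediate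
19 | trimethylsilyl ester of the acrylic acid from 18, C1–OSiMe3 | [C@@H]12[C@H](C(=C)C(=O)O[Si](C)(C)C)C[C@@H](O1)[C@H](C)[C@@](O[Si](C)(C)C)(C(=O)C[C@@H](C)O[Si](C)(C)C(C)(C)C)[C@H]2OC(=O)[C@H](C)CC | intermediate
20 | lactone with C9–OSiMe3, C1–OSiMe3 and C4–OTBS | C=C1C(=O)O[C@@H]2[C@H]1C[C@@H](O[Si](C)(C)C)[C@H](C)[C@@](O[Si](C)(C)C)(C(=O)C[C@@H](C)O[Si](C)(C)C(C)(C)C)[C@H]2OC(=O)[C@H](C)CC | intermediate
21 | C4 tert-butyldimethylsilyl ether of the target | C=C1C(=O)O[C@@H]2[C@H]1C[C@@H](O)[C@H](C)[C@@](O)(C(=O)C[C@@H](C)O[Si](C)(C)C(C)(C)C)[C@H]2OC(=O)[C@H](C)CC | intermediate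
22 | CNP0291806.5: cis-fused 6α,12-lactone with 1α-OH, 5β-(R)-2-methylbutanoyloxy, 9β-OH, 10α-methyl and (4R)-hydroxyl | C=C1C(=O)O[C@@H]2[C@H]1C[C@@H](O)[C@H](C)[C@@](O)(C(=O)C[C@@H](C)O)[C@H]2OC(=O)[C@H](C)CC | target

**Step count and risks**

Total steps: 11. Longest linear sequence: 10 (steps 1 to 4 and 6 to 11).

Steps most likely to fail:

1. Step 10 (Proposed new method). The internal displacement at C6 may be too slow, because C6 has the acyloxy-bearing C5 as neighbour; the oxonium ion would then be opened at C9 by an external nucleophile, or the silylated α-ketol would decompose. Fallback with known reaction types, from 18 back to 21: Me2BBr (CH2Cl2, −78 → 0 °C) should cleave the bridge by SN2 attack of bromide at the less hindered, undeactivated C9 (inversion) and give the bromo alcohol F1, which keeps the β-hydroxyl on C6. MsCl and Et3N should give the mesylate F2. Warming F2 in (CF3)2CHOH buffered with 2,6-lutidine should let the ester carbonyl displace the mesylate at C6 from the α face (inversion, loss of 2-methylpropene) and give the bromo lactone F3. HCO2Cs in DMF should replace the α-bromide at C9 under a second inversion to give the β-formate F4, and KHCO3 in MeOH should remove the formyl group to reach 21.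

2. Step 9. Regiocontrol may be lost (water entering at C3), or the tertiary propargylic alcohol may undergo Meyer–Schuster rearrangement. Fallback, from 17 back to 18: oxygen is delivered to C2 from the C1 hydroxyl instead of from the ester. AgOAc (10 mol%), DBU (20 mol%) and CO2 (1 MPa) in MeCN should convert 17 by carboxylative 5-exo-dig cyclisation into the (Z)-alkylidene cyclic carbonate F5, and mild hydrolysis (K2CO3, wet MeCN, 0 °C) should open the enol carbonate to the α-hydroxy ketone 18.

3. Step 2. The two unsymmetrical partners may combine with poor regiocontrol, or the oxyallyl cation may be consumed by the solvent before it meets the furan. Fallback, from 2 back to 4: a cation that bonds stepwise and carries a temporary methoxy group. Commercial 1,1-dimethoxybutan-2-one with Et3SiOTf and Et3N should give the (Z)-silyl enol ether F6. With catalytic Me3SiOTf in CH2Cl2 at −78 °C its acetal should ionise to a methoxy-substituted siloxyallyl cation whose oxocarbenium carbon attacks the nucleophilic furan carbon next to the side chain of 2 first, so that ring closure can only place the methyl-bearing carbon at the remote bridgehead (methoxy ketone F7). SmI2 (THF/MeOH, −78 °C) should then remove the α-methoxy group reductively and return 4.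

Further compounds
F1 | step 10 | bromo alcohol: ring-opened cycloheptane from 18 with C6 β-hydroxyl and C9 α-bromide (tert-butyl acrylate retained) | O[C@H]1[C@H](C(=C)C(=O)OC(C)(C)C)C[C@H](Br)[C@H](C)[C@@](O)(C(=O)C[C@@H](C)O[Si](C)(C)C(C)(C)C)[C@H]1OC(=O)[C@H](C)CC
F2 | step 10 | C6 β-methanesulfonate of F1 | CS(=O)(=O)O[C@H]1[C@H](C(=C)C(=O)OC(C)(C)C)C[C@H](Br)[C@H](C)[C@@](O)(C(=O)C[C@@H](C)O[Si](C)(C)C(C)(C)C)[C@H]1OC(=O)[C@H](C)CC
F3 | step 10 | bromo lactone: analogue of 21 with C9 α-bromide in place of the β-hydroxyl | C=C1C(=O)O[C@@H]2[C@H]1C[C@H](Br)[C@H](C)[C@@](O)(C(=O)C[C@@H](C)O[Si](C)(C)C(C)(C)C)[C@H]2OC(=O)[C@H](C)CC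
F4 | step 10 | C9 β-formate of 21 | C=C1C(=O)O[C@@H]2[C@H]1C[C@@H](OC=O)[C@H](C)[C@@](O)(C(=O)C[C@@H](C)O[Si](C)(C)C(C)(C)C)[C@H]2OC(=O)[C@H](C)CC
F5 | step 9 | (Z)-alkylidene cyclic carbonate from 17 (spiro 1,3-dioxolan-2-one at C1, exocyclic C2=C3) | [C@@H]12[C@H](C(=C)C(=O)OC(C)(C)C)C[C@@H](O1)[C@H](C)[C@]3(OC(=O)O/C3=C\[C@@H](C)O[Si](C)(C)C(C)(C)C)[C@H]2OC(=O)[C@H](C)CC
F6 | step 2 | (Z)-1,1-dimethoxy-2-(triethylsilyloxy)but-2-ene | C/C=C(\O[Si](CC)(CC)CC)C(OC)OC
F7 | step 2 | racemic 4-methoxy analogue of 4 (C5 methoxy equatorial, α) | [C@@H]12C(CC(=O)OC(C)(C)C)=C[C@@H](O1)[C@H](C)C(=O)[C@@H]2OC
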